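I began with the balance.

common to all: starting material 0.12 M
- larch: protic impurity 0.12 M; enzyme 0.17 mM; run made earlier
- birch: protic impurity 0.12 M; enzyme 0.26 mM; run made earlier
- flask: protic impurity 0.120 M; enzyme 0.12 mM; time 10 h
- larch (time / h: product / %, starting material / %): 0.133: 47.3, 23.7; 0.250: 56.8, 8.1; 0.667: 56.8, 3.8; 1.33: 51.2, 3.2; 3.00: 41.6, 2.8; 8.00: 25.1, 1.6
- birch (time / h: product / %, starting material / %): 0.133: 60.4, 15.1; 0.250: 67.1, 6.1; 0.667: 62.7, 3.7; 1.33: 55.3, 3.0; 3.00: 42.1, 3.5; 8.00: 24.9, 1.8

(readings scatter by 0.5 percentage points)
* the moment within 10 h at which there is most product
* the amount of product, in percent of the starting material charged, at that time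

At 0.250 h the larch run was short of its charge by 35.1% and the birch run by 26.8%, so less was missing with more enzyme. I took the missing part to be starting material quenched one for one by the protic impurity.

Then I ordered the time scales. From the first readings of both runs, taken as linear in enzyme, I reckoned that starting material in the flask would disappear at 8.94 h⁻¹, a lifetime of 0.112 h. Next, the late ratio [starting material]/[product] averaged 7.16%. I read this as the equilibrium of the enzyme step, and I expected product to peak on reaching it. Slowest, larch product fell with a lifetime of 9.90 h, far longer.

Dividing the enzyme rate by the quenching rate removes time. [Starting material] cancels as well for a one-way enzyme step, but I had just read this step as reversible, so the g below is an effective number read from the runs, with the back reaction folded in, and the line is an approximation: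

product = g × ln(charge / impurity left), with impurity left = product + starting material (shares of charge)

The readings at 0.250 h gave g/[enzyme] as 7.73 mM⁻¹ in larch and 8.27 mM⁻¹ in birch. I carried their mean, 8.00 mM⁻¹, as the split number, an effective selectivity factor per unit of enzyme. For the flask g is 0.960, and at the peak:

product + starting material = exp(−product / g), with starting material = 7.16% × product

This gave 53.4% product, with starting material at 3.83%, reached after 0.365 h.

The forecast said 49% at 0.6 h, holding that “starting material settles at about 6.5% of product”.

The flask gave 53.0% at 0.477 h, later than my time.

    starting material + enzyme ⇌ complex (K = 4.70 M⁻¹, k = 760 M⁻¹ s⁻¹)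
    complex ⇌ enzyme + product (K = 2.80 M, k = 3.30 s⁻¹)
    starting material + protic impurity → quenched substrate (k = 0.0110 M⁻¹ s⁻¹)

A neighbouring flask held 0.0480 mM of enzyme, with everything else as in the flask. The split number gave it a g of 0.384, and the same peak equation then gave 36.2% product. The neighbouring flask itself reached 36.7%.

The readings were generated by integration for substances that don't exist; scatter was added.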